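**Strategy.** The bridging furanone oxygen sits on C4, allylic to the C5=C6 enol-lactone alkene of the butenolide ring (C6, C7, C11, C12, O). This O–C4–C5=C6 array is the product of a vinylogous E1cB opening of a 4,5-epoxide by the acidic C6–H of a butenolide. The route therefore rests on a ten-membered epoxy butenolide carbocycle in which C1–C3 is a β-methoxy enone (masked 1,3-diketone). In one operation base unveils the C4 hydroxyl and the dienol lactone, then acid closes O–C1 across the ring, expels methanol to give the 3(2H)-furanone and removes both silyl groups. The C6 epimers from the ring-forming chromium-mediated coupling converge.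

Key step: step 13

Remark on locants (germacrane-type, used throughout): C1 = furanone carbon bonded to the ring oxygen and C10; C2 = furanone CH; C3 = furanone C=O; C4 = C(CH3)(O); C5=C6 = exocyclic alkene; C6, C7, C11, C12 = butenolide carbons; C13 = CH2OH on C11; C8 = CH(O-acyl); C9 = CH2; C10 = CH(CH3). The target is 4S,8S,10S with C4 and C7 cis on C5=C6. TBS = tert-butyldimethylsilyl.

Assumption: (R,R)-ProPhenol is taken to deliver the S carbinol at C8 in step 3; should the facial sense be the opposite, the (S,S)-ligand is used.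

Step 1
Reactants: 1 (4R)-4-benzyl-3-propanoyl-1,3-oxazolidin-2-one
Product: 2 (4R)-4-benzyl-3-[(2S)-2-methylpent-4-enoyl]-1,3-oxazolidin-2-one
Conditions: NaN(SiMe3)2, THF, −78 °C; allyl iodide
Reagents that add atoms: allyl iodide, C=CCI
Why: Evans asymmetric alkylation: the chelated sodium Z-enolate is allylated on the face opposite to the benzyl group, which should set C10 (S) with high diastereoselectivity.

Step 2
Reactants: 2 (4R)-4-benzyl-3-[(2S)-2-methylpent-4-enoyl]-1,3-oxazolidin-2-one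
Product: 4 (4R)-4-benzyl-3-[(2S)-2-methyl-4-oxobutanoyl]-1,3-oxazolidin-2-one, via ozonide 3 (not isolated)
Conditions: O3, CH2Cl2, −78 °C; then PPh3
Reagents that add atoms: ozone, [O-][O+]=O
Why: Ozonolysis with reductive work-up cleaves the only C=C bond to the C8 aldehyde and leaves the imide and the α-stereocentre untouched.

Step 3
Reactants: 4 (4R)-4-benzyl-3-[(2S)-2-methyl-4-oxobutanoyl]-1,3-oxazolidin-2-one
Product: 6 methyl 3-[(2S,4S)-4-methyl-5-oxooxolan-2-yl]prop-2-ynoate, via hydroxy ynoate imide 5 (not isolated)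
Conditions: methyl propiolate, Me2Zn, (R,R)-ProPhenol (cat.), Ph3PO (cat.), toluene, 0 °C; then rt
Reagents that add atoms: methyl propiolate, C#CC(=O)OC
Why: Zinc/ProPhenol-catalysed asymmetric alkynylation of the aldehyde should set C8 (S) under catalyst control, and the γ-zinc alkoxide then lactonises onto the activated N-acyl oxazolidinone (intramolecular acyl transfer), which removes the auxiliary and ties C8–O to C1 as a γ-lactone.

Step 4
Reactants: 6 methyl 3-[(2S,4S)-4-methyl-5-oxooxolan-2-yl]prop-2-ynoate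
Product: 8 methyl (2Z)-2-(hydroxymethyl)-3-iodo-3-[(2S,4S)-4-methyl-5-oxooxolan-2-yl]prop-2-enoate, via allenyl ketene acetal 7 (not isolated)
Conditions: Me3SiI, CH2Cl2, −78 °C; then CH2O (monomer in THF), BF3·OEt2 (cat.), −78 °C; aq. NaHCO3
Reagents that add atoms: iodotrimethylsilane, C[Si](C)(C)I; formaldehyde, C=O
Why: Iodo-aldol (halo Baylis–Hillman-type) reaction: conjugate addition of iodide gives the allenyl ketene acetal 7, and its Mukaiyama aldol with formaldehyde at −78 °C should take place anti to iodine, as protonation does in the anti-hydroiodination of 2-alkynoates, so that iodine ends up cis to the ester (Z).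

Step 5
Reactants: 8 methyl (2Z)-2-(hydroxymethyl)-3-iodo-3-[(2S,4S)-4-methyl-5-oxooxolan-2-yl]prop-2-enoate
Product: 9 methyl (2Z)-2-{[(tert-butyldimethylsilyl)oxy]methyl}-3-iodo-3-[(2S,4S)-4-methyl-5-oxooxolan-2-yl]prop-2-enoate
Conditions: TBSCl, imidazole, DMF, 0 °C
Reagents that add atoms: tert-butyldimethylsilyl chloride, CC(C)(C)[Si](C)(C)Cl
Why: Standard silylation of the primary allylic alcohol protects C13–OH for the organometallic steps.

Step 6
Reactants: 10 (2Z)-3-methylpent-2-en-4-yn-1-ol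
Product: 11 [(2S,3R)-3-ethynyl-3-methyloxiran-2-yl]methanol
Conditions: Ti(OiPr)4 (cat.), L-(+)-diethyl tartrate (cat.), t-BuOOH, 4 Å MS, CH2Cl2, −20 °C
Reagents that add atoms: tert-butyl hydroperoxide, CC(C)(C)OO
Why: Sharpless asymmetric epoxidation of a nerol-type (Z)-3,3-disubstituted allylic alcohol: L-(+)-tartrate should deliver oxygen to the face that gives the 2S,3R cis-epoxide, which fixes the quaternary C4 by reagent control.

Step 7
Reactants: 11 [(2S,3R)-3-ethynyl-3-methyloxiran-2-yl]methanol; 9 methyl (2Z)-2-{[(tert-butyldimethylsilyl)oxy]methyl}-3-iodo-3-[(2S,4S)-4-methyl-5-oxooxolan-2-yl]prop-2-enoate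
Product: 13 methyl (2Z,4S,6S,8E)-2-{[(tert-butyldimethylsilyl)oxy]methyl}-4-hydroxy-9-[(2S,3S)-3-(hydroxymethyl)-2-methyloxiran-2-yl]-3-iodo-9-methoxy-6-methyl-7-oxonona-2,8-dienoate, via hydroxy ynone 12 (not isolated)
Conditions: 11, n-BuLi (2.0 equiv), THF, −78 °C; CeCl3; 9, −78 °C; AcOH; then MeOH, DABCO (cat.), 0 °C
Reagents that add atoms: methanol, CO
Why: Acetylide addition to a γ-lactone (the cerium reagent suppresses α-deprotonation) gives the γ-hydroxy ynone 12 with liberation of C8–OH, and amine-catalysed conjugate addition of methanol masks the ynone as the (E)-β-methoxy enone, a 1,3-diketone equivalent that is inert to the chromium reagents used later.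

Step 8
Reactants: 13 methyl (2Z,4S,6S,8E)-2-{[(tert-butyldimethylsilyl)oxy]methyl}-4-hydroxy-9-[(2S,3S)-3-(hydroxymethyl)-2-methyloxiran-2-yl]-3-iodo-9-methoxy-6-methyl-7-oxonona-2,8-dienoate
Product: 14 methyl (2Z,4S,6S,8E)-2-{[(tert-butyldimethylsilyl)oxy]methyl}-9-[(2S,3R)-3-formyl-2-methyloxiran-2-yl]-4-hydroxy-3-iodo-9-methoxy-6-methyl-7-oxonona-2,8-dienoate
Conditions: Cu(MeCN)4OTf, 2,2'-bipyridine, TEMPO, N-methylimidazole (all cat.), air, MeCN, rt
Reagents that add atoms: none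
Why: Copper/nitroxyl aerobic oxidation is selective for the primary C6 alcohol over the hindered secondary C8 alcohol and is mild enough for the epoxide and the enol ether.

Step 9
Reactants: 15 ethyl 2-(hydroxymethyl)prop-2-enoate
Product: 16 ethyl 2-{[(tert-butyldimethylsilyl)oxy]methyl}prop-2-enoate
Conditions: TBSCl, imidazole, CH2Cl2, 0 °C
Reagents that add atoms: tert-butyldimethylsilyl chloride, CC(C)(C)[Si](C)(C)Cl
Why: Silylation of the primary alcohol.

Step 10
Reactants: 16 ethyl 2-{[(tert-butyldimethylsilyl)oxy]methyl}prop-2-enoate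
Product: 17 2-{[(tert-butyldimethylsilyl)oxy]methyl}prop-2-enoic acid
Conditions: LiOH, THF/H2O, 0 °C; then 1 M HCl
Reagents that add atoms: lithium hydroxide, [Li+].[OH-]
Why: Saponification of the ethyl ester at 0 °C should give the acid without conjugate addition or silyl loss.

Step 11
Reactants: 14 methyl (2Z,4S,6S,8E)-2-{[(tert-butyldimethylsilyl)oxy]methyl}-9-[(2S,3R)-3-formyl-2-methyloxiran-2-yl]-4-hydroxy-3-iodo-9-methoxy-6-methyl-7-oxonona-2,8-dienoate; 17 2-{[(tert-butyldimethylsilyl)oxy]methyl}prop-2-enoic acid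
Product: 19 methyl (2Z,4S,6S,8E)-2-{[(tert-butyldimethylsilyl)oxy]methyl}-4-{[2-({[tert-butyldimethylsilyl]oxy}methyl)prop-2-enoyl]oxy}-9-[(2S,3R)-3-formyl-2-methyloxiran-2-yl]-3-iodo-9-methoxy-6-methyl-7-oxonona-2,8-dienoate, via mixed anhydride 18 (not isolated)
Conditions: 17, 2,4,6-trichlorobenzoyl chloride, Et3N, THF; then 14, DMAP (cat.), toluene, 0 °C
Reagents that add atoms: none
Why: Yamaguchi esterification acylates the only free hydroxyl group (C8–OH) before a second secondary alcohol is created at C6.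

Step 12
Reactants: 19 methyl (2Z,4S,6S,8E)-2-{[(tert-butyldimethylsilyl)oxy]methyl}-4-{[2-({[tert-butyldimethylsilyl]oxy}methyl)prop-2-enoyl]oxy}-9-[(2S,3R)-3-formyl-2-methyloxiran-2-yl]-3-iodo-9-methoxy-6-methyl-7-oxonona-2,8-dienoate
Product: 21 (4S,5S,8S,10S)-13-[(tert-butyldimethylsilyl)oxy]-8-{[2-({[tert-butyldimethylsilyl]oxy}methyl)prop-2-enoyl]oxy}-4,5-epoxy-3-methoxy-1-oxogermacra-2E,7(11)-dien-12,6-olide (C6 epimers), via seco hydroxy ester 20 (not isolated)
Conditions: CrCl2 (10 equiv), NiCl2 (cat.), DMSO/THF, rt, 2 mM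
Reagents that add atoms: none
Why: Intramolecular Nozaki–Hiyama–Kishi reaction: the alkenylchromium formed from the activated (Z)-β-iodo enoate adds to the aldehyde and the C6 alkoxide lactonises onto the cis ester, so that the ten-membered carbocycle and the butenolide close together, the C6 configuration being irrelevant because step 13 makes C6 trigonal.

Step 13
Reactants: 21 (4S,5S,8S,10S)-13-[(tert-butyldimethylsilyl)oxy]-8-{[2-({[tert-butyldimethylsilyl]oxy}methyl)prop-2-enoyl]oxy}-4,5-epoxy-3-methoxy-1-oxogermacra-2E,7(11)-dien-12,6-olide (C6 epimers)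
Product: 24 (4S,8S,10S)-13-hydroxy-8-{[2-(hydroxymethyl)prop-2-enoyl]oxy}-3-oxo-1,4-epoxygermacra-1,5E,7(11)-trien-12,6-olide (CNP0261115.1), via hydroxy dienolide 22 (not isolated), via bis-silyl furanone 23 (not isolated)
Conditions: DBU (0.2 equiv), CH2Cl2, −20 °C; then 48% aq. HF, MeCN, 0 °C to rt
Reagents that add atoms: water, O
Why: DBU removes the acidic γ-proton at C6 of the butenolide and the 2-oxidofuran so formed opens the 4,5-epoxide by vinylogous E1cB elimination, which creates the C5=C6 enol-lactone alkene and the free tertiary C4 hydroxyl (22). In aqueous HF the C4 hydroxyl adds across the ring to the C1 carbonyl of the β-methoxy enone (5-exo-trig), the hemiketal loses water and the 3-methoxyfuranyl cation is hydrolysed with loss of methanol, which closes the furanone ring O–C1=C2–C3(=O)–C4 (23), and the same acid cleaves both silyl ethers. The closest known reactions are the base-induced isomerisation of glaucolide-type 4,5-epoxy-7(11)-en-12,6-olides to hirsutinolides and the acid cyclisation of γ-hydroxy β-alkoxy enones to 3(2H)-furanones. No stereocentre is created: C4 keeps the configuration from step 6 because its C–O bond is never broken, and the C5=C6 geometry (C4 cis to C7) is imposed by the ten-membered ring. The C6 epimers of 21 converge because C6 becomes trigonal. The step needs attack of the C4 hydroxyl alone at C1, which is secured because C8–O is already acylated and no other hydroxyl can reach C1 through a five-membered transition state, and the base is quenched before the furanone appears.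

**Compound list**

1 | (4R)-4-benzyl-3-propanoyl-1,3-oxazolidin-2-one | CCC(=O)N1[C@H](Cc2ccccc2)COC1=O | starting material
2 | (4R)-4-benzyl-3-[(2S)-2-methylpent-4-enoyl]-1,3-oxazolidin-2-one | C=CC[C@H](C)C(=O)N1[C@H](Cc2ccccc2)COC1=O | intermediate
3 | (4R)-4-benzyl-3-[(2S)-2-methyl-3-(1,2,4-trioxolan-3-yl)propanoyl]-1,3-oxazolidin-2-one (ozonide, not isolated) | C1OC(C[C@H](C)C(=O)N2[C@H](Cc3ccccc3)COC2=O)OO1 | intermediate
4 | (4R)-4-benzyl-3-[(2S)-2-methyl-4-oxobutanoyl]-1,3-oxazolidin-2-one | O=CC[C@H](C)C(=O)N1[C@H](Cc2ccccc2)COC1=O | intermediate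
5 | methyl (4S,6S)-7-[(4R)-4-benzyl-2-oxo-1,3-oxazolidin-3-yl]-4-hydroxy-6-methyl-7-oxohept-2-ynoate (not isolated) | COC(=O)C#C[C@@H](O)C[C@H](C)C(=O)N1[C@H](Cc2ccccc2)COC1=O | intermediate
6 | methyl 3-[(2S,4S)-4-methyl-5-oxooxolan-2-yl]prop-2-ynoate | COC(=O)C#C[C@@H]1C[C@H](C)C(=O)O1 | intermediate
7 | {[3-iodo-1-methoxy-3-[(2S,4S)-4-methyl-5-oxooxolan-2-yl]propa-1,2-dien-1-yl]oxy}trimethylsilane (not isolated) | COC(O[Si](C)(C)C)=C=C(I)[C@@H]1C[C@H](C)C(=O)O1 | intermediate
8 | methyl (2Z)-2-(hydroxymethyl)-3-iodo-3-[(2S,4S)-4-methyl-5-oxooxolan-2-yl]prop-2-enoate | COC(=O)/C(CO)=C(\I)[C@@H]1C[C@H](C)C(=O)O1 | intermediate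
9 | methyl (2Z)-2-{[(tert-butyldimethylsilyl)oxy]methyl}-3-iodo-3-[(2S,4S)-4-methyl-5-oxooxolan-2-yl]prop-2-enoate | COC(=O)/C(CO[Si](C)(C)C(C)(C)C)=C(\I)[C@@H]1C[C@H](C)C(=O)O1 | intermediate
10 | (2Z)-3-methylpent-2-en-4-yn-1-ol | C#C/C(C)=C\CO | starting material
11 | [(2S,3R)-3-ethynyl-3-methyloxiran-2-yl]methanol | OC[C@@H]1O[C@]1(C)C#C | intermediate
12 | methyl (2Z,4S,6S)-2-{[(tert-butyldimethylsilyl)oxy]methyl}-4-hydroxy-9-[(2R,3S)-3-(hydroxymethyl)-2-methyloxiran-2-yl]-3-iodo-6-methyl-7-oxonon-2-en-8-ynoate (not isolated) | OC[C@@H]1O[C@]1(C)C#CC(=O)[C@@H](C)C[C@H](O)/C(I)=C(\CO[Si](C)(C)C(C)(C)C)C(=O)OC | intermediate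
13 | methyl (2Z,4S,6S,8E)-2-{[(tert-butyldimethylsilyl)oxy]methyl}-4-hydroxy-9-[(2S,3S)-3-(hydroxymethyl)-2-methyloxiran-2-yl]-3-iodo-9-methoxy-6-methyl-7-oxonona-2,8-dienoate | OC[C@@H]1O[C@]1(C)/C(OC)=C\C(=O)[C@@H](C)C[C@H](O)/C(I)=C(\CO[Si](C)(C)C(C)(C)C)C(=O)OC | intermediate
14 | methyl (2Z,4S,6S,8E)-2-{[(tert-butyldimethylsilyl)oxy]methyl}-9-[(2S,3R)-3-formyl-2-methyloxiran-2-yl]-4-hydroxy-3-iodo-9-methoxy-6-methyl-7-oxonona-2,8-dienoate | O=C[C@@H]1O[C@]1(C)/C(OC)=C\C(=O)[C@@H](C)C[C@H](O)/C(I)=C(\CO[Si](C)(C)C(C)(C)C)C(=O)OC | intermediate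
15 | ethyl 2-(hydroxymethyl)prop-2-enoate | C=C(CO)C(=O)OCC | starting material
16 | ethyl 2-{[(tert-butyldimethylsilyl)oxy]methyl}prop-2-enoate | C=C(CO[Si](C)(C)C(C)(C)C)C(=O)OCC | intermediate
17 | 2-{[(tert-butyldimethylsilyl)oxy]methyl}prop-2-enoic acid | C=C(CO[Si](C)(C)C(C)(C)C)C(=O)O | intermediate
18 | 2-{[(tert-butyldimethylsilyl)oxy]methyl}prop-2-enoic 2,4,6-trichlorobenzoic anhydride (not isolated) | C=C(CO[Si](C)(C)C(C)(C)C)C(=O)OC(=O)c1c(Cl)cc(Cl)cc1Cl | intermediate
19 | methyl (2Z,4S,6S,8E)-2-{[(tert-butyldimethylsilyl)oxy]methyl}-4-{[2-({[tert-butyldimethylsilyl]oxy}methyl)prop-2-enoyl]oxy}-9-[(2S,3R)-3-formyl-2-methyloxiran-2-yl]-3-iodo-9-methoxy-6-methyl-7-oxonona-2,8-dienoate | O=C[C@@H]1O[C@]1(C)/C(OC)=C\C(=O)[C@@H](C)C[C@H](OC(=O)C(=C)CO[Si](C)(C)C(C)(C)C)/C(I)=C(\CO[Si](C)(C)C(C)(C)C)C(=O)OC | intermediate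
20 | ten-membered seco hydroxy ester: (4S,5S,8S,10S)-methyl 13-[(tert-butyldimethylsilyl)oxy]-8-acyloxy-4,5-epoxy-6-hydroxy-3-methoxy-1-oxogermacra-2E,7(11)E-dien-12-oate, C6 epimers (not isolated) | C[C@H]1C[C@H](OC(=O)C(=C)CO[Si](C)(C)C(C)(C)C)/C(=C(\CO[Si](C)(C)C(C)(C)C)C(=O)OC)C(O)[C@@H]2O[C@]2(C)/C(OC)=C\C1=O | intermediate
21 | (4S,5S,8S,10S)-13-[(tert-butyldimethylsilyl)oxy]-8-{[2-({[tert-butyldimethylsilyl]oxy}methyl)prop-2-enoyl]oxy}-4,5-epoxy-3-methoxy-1-oxogermacra-2E,7(11)-dien-12,6-olide (C6 epimers) | C[C@H]1C[C@H](OC(=O)C(=C)CO[Si](C)(C)C(C)(C)C)C2=C(CO[Si](C)(C)C(C)(C)C)C(=O)OC2[C@@H]3O[C@]3(C)/C(OC)=C\C1=O | intermediate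
22 | (4S,8S,10S)-13-[(tert-butyldimethylsilyl)oxy]-8-{[2-({[tert-butyldimethylsilyl]oxy}methyl)prop-2-enoyl]oxy}-4-hydroxy-3-methoxy-1-oxogermacra-2E,5E,7(11)-trien-12,6-olide (not isolated) | C[C@H]1C[C@H](OC(=O)C(=C)CO[Si](C)(C)C(C)(C)C)C2=C(CO[Si](C)(C)C(C)(C)C)C(=O)O/C2=C/[C@](C)(O)/C(OC)=C\C1=O | intermediate
23 | (4S,8S,10S)-13-[(tert-butyldimethylsilyl)oxy]-8-{[2-({[tert-butyldimethylsilyl]oxy}methyl)prop-2-enoyl]oxy}-3-oxo-1,4-epoxygermacra-1,5E,7(11)-trien-12,6-olide (not isolated) | C=C(CO[Si](C)(C)C(C)(C)C)C(=O)O[C@H]1C[C@H](C)C2=CC(=O)[C@](C)(/C=C3/OC(=O)C(CO[Si](C)(C)C(C)(C)C)=C31)O2 | intermediate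
24 | (4S,8S,10S)-13-hydroxy-8-{[2-(hydroxymethyl)prop-2-enoyl]oxy}-3-oxo-1,4-epoxygermacra-1,5E,7(11)-trien-12,6-olide (CNP0261115.1) | C=C(CO)C(=O)O[C@H]1C[C@H](C)C2=CC(=O)[C@](C)(/C=C3/OC(=O)C(CO)=C31)O2 | target

**Step count.** Total: 13 steps. Longest linear sequence: 10 steps (steps 1, 2, 3, 4, 5, 7, 8, 11, 12, 13).

**Steps most likely to fail**

Step 12. What may go wrong: β-elimination of the C8 carboxylate from the alkenylchromium to an allene, or intermolecular coupling outpacing closure of the ten-membered ring. The fallback sets out from 14 and closes the ring before the ester is installed, so that C8 carries a chromium alkoxide in place of a leaving group. Treatment of 14 with CrCl2 and NiCl2 (cat.) in DMSO/THF at high dilution should give the macrocyclic epoxy butenolide alcohol F1. Esterification of F1 with 17 (N,N'-diisopropylcarbodiimide, DMAP, DMAP hydrochloride, CH2Cl2, 0 °C) comes back to the route at 21.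

Step 4. What may go wrong: loss of kinetic control in the aldol step, with equilibration to the isomer that has iodine trans to the ester (unable to lactonise in step 12), or protonation of 7 before C–C bond formation. The fallback sets out from 6 and fixes the alkene geometry by chelation-controlled enolisation. Conjugate addition of pyrrolidine and mild acid hydrolysis should give the β-keto ester F2. Hydroxymethylation (aqueous formaldehyde, KHCO3 cat.) should give the hydroxymethyl keto ester F3, and silylation the TBS ether F4. Triflation of the chelated lithium enolate (Tf2O, aq. LiOH, toluene) should give the (Z)-enol triflate F5. Stannylation (Me3SnSnMe3, Pd(PPh3)4, LiCl) should give the (Z)-alkenylstannane F6, and iododestannylation (I2, CH2Cl2) comes back to the route at 9.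

Step 7. What may go wrong: collapse of the lactol alkoxide to the ynone in the basic medium, followed by a second acetylide addition or conjugate addition of alkoxide, and deprotonation of the lactone at C10 with loss of configuration. The fallback sets out from 9 and uses an acyl donor whose tetrahedral adduct is stable until work-up. Opening of the lactone with MeNH(OMe)·HCl and Me3Al should give the hydroxy Weinreb amide F7, and silylation (Et3SiCl, imidazole) the triethylsilyl ether F8. Addition of the dilithio derivative of 11 to F8, followed by MeOH and DABCO, should give the β-methoxy enone triethylsilyl ether F9. Selective removal of the triethylsilyl group (PPTS, MeOH, 0 °C) comes back to the route at 13.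

**Further compounds**

F1 | step 12 | (4S,5S,8S,10S)-13-[(tert-butyldimethylsilyl)oxy]-4,5-epoxy-8-hydroxy-3-methoxy-1-oxogermacra-2E,7(11)-dien-12,6-olide (C6 epimers) | C[C@H]1C[C@H](O)C2=C(CO[Si](C)(C)C(C)(C)C)C(=O)OC2[C@@H]3O[C@]3(C)/C(OC)=C\C1=O
F2 | step 4 | methyl 3-[(2S,4S)-4-methyl-5-oxooxolan-2-yl]-3-oxopropanoate | COC(=O)CC(=O)[C@@H]1C[C@H](C)C(=O)O1
F3 | step 4 | methyl 2-(hydroxymethyl)-3-[(2S,4S)-4-methyl-5-oxooxolan-2-yl]-3-oxopropanoate (C2 epimers) | COC(=O)C(CO)C(=O)[C@@H]1C[C@H](C)C(=O)O1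
F4 | step 4 | methyl 2-{[(tert-butyldimethylsilyl)oxy]methyl}-3-[(2S,4S)-4-methyl-5-oxooxolan-2-yl]-3-oxopropanoate (C2 epimers) | COC(=O)C(CO[Si](C)(C)C(C)(C)C)C(=O)[C@@H]1C[C@H](C)C(=O)O1
F5 | step 4 | methyl (2Z)-2-{[(tert-butyldimethylsilyl)oxy]methyl}-3-[(2S,4S)-4-methyl-5-oxooxolan-2-yl]-3-{[(trifluoromethyl)sulfonyl]oxy}prop-2-enoate | COC(=O)/C(CO[Si](C)(C)C(C)(C)C)=C(\OS(=O)(=O)C(F)(F)F)[C@@H]1C[C@H](C)C(=O)O1
F6 | step 4 | methyl (2Z)-2-{[(tert-butyldimethylsilyl)oxy]methyl}-3-[(2S,4S)-4-methyl-5-oxooxolan-2-yl]-3-(trimethylstannyl)prop-2-enoate | COC(=O)/C(CO[Si](C)(C)C(C)(C)C)=C(\[Sn](C)(C)C)[C@@H]1C[C@H](C)C(=O)O1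
F7 | step 7 | methyl (2Z,4S,6S)-2-{[(tert-butyldimethylsilyl)oxy]methyl}-4-hydroxy-3-iodo-7-[methoxy(methyl)amino]-6-methyl-7-oxohept-2-enoate | COC(=O)/C(CO[Si](C)(C)C(C)(C)C)=C(\I)[C@@H](O)C[C@H](C)C(=O)N(C)OC
F8 | step 7 | methyl (2Z,4S,6S)-2-{[(tert-butyldimethylsilyl)oxy]methyl}-3-iodo-7-[methoxy(methyl)amino]-6-methyl-7-oxo-4-[(triethylsilyl)oxy]hept-2-enoate | COC(=O)/C(CO[Si](C)(C)C(C)(C)C)=C(\I)[C@@H](O[Si](CC)(CC)CC)C[C@H](C)C(=O)N(C)OC
F9 | step 7 | methyl (2Z,4S,6S,8E)-2-{[(tert-butyldimethylsilyl)oxy]methyl}-9-[(2S,3S)-3-(hydroxymethyl)-2-methyloxiran-2-yl]-3-iodo-9-methoxy-6-methyl-7-oxo-4-[(triethylsilyl)oxy]nona-2,8-dienoate | OC[C@@H]1O[C@]1(C)/C(OC)=C\C(=O)[C@@H](C)C[C@H](O[Si](CC)(CC)CC)/C(I)=C(\CO[Si](C)(C)C(C)(C)C)C(=O)OC
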